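**Assumption:** read from the SMILES, the target is (1S,2S) at the ring (tertiary OH trans to the side chain, ring methyl cis to it) with all three olefins E. Organometallic species made and consumed in one flask are not numbered.

## Retrosynthetic overview

1. Target 17 ⇐ TBS ether 16 ⇐ B-alkyl Suzuki–Miyaura coupling at C9–C10 of the C14 ring vinyl iodide 10 with the 9-BBN adduct of the C11 triene 15.
2. 10 ⇐ alkynol 9 (Zr-catalysed carboalumination/iodination) ⇐ trans-fused δ-lactone 7 (DIBAL, then Ohira–Bestmann).
3. The only carbocycle and both stereocentres are made in one step: enantioselective proton-initiated cyclisation of (E)-dienoic acid 6 to lactone 7. The cyclohexane and a temporary lactone ring form together; the lactone ring is opened in step 6.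
4. Acid 6 and triene 15 both derive from enyne 3 (homoprenyl bromide + acetylide). Carboalumination fixes each E-trisubstituted olefin; 15 is reached via geraniol, SeO2 oxidation and methylenation.

## Route

**Step 1**
Reactants: 1 (5-bromo-2-methylpent-2-ene), 2 (lithium acetylide–ethylenediamine complex)
Product: 3 (6-methylhept-5-en-1-yne)
Conditions: DMSO, 5 °C → rt
Reagents that add atoms: none
Why: SN2 alkylation of acetylide by an unhindered primary homoallylic bromide in a dipolar aprotic solvent.

**Step 2**
Reactants: 3
Product: 4 ((E)-1-iodo-2,6-dimethylhepta-1,5-diene)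
Conditions: AlMe3 (2 equiv), Cp2ZrCl2 (20 mol %), CH2Cl2, 0 °C → rt; then I2, THF, −30 → 0 °C
Reagents that add atoms: trimethylaluminium, C[Al](C)C (the methyl); iodine, II
Why: Negishi Zr-catalysed carboalumination adds Me–Al syn across the terminal alkyne with Me on the internal carbon, and iodinolysis with retention gives the E-vinyl iodide; the trisubstituted olefin is inert.

**Step 3**
Reactants: 4, 5 (β-propiolactone, oxetan-2-one)
Product: 6 ((4E)-5,9-dimethyldeca-4,8-dienoic acid)
Conditions: t-BuLi (2.1 equiv), Et2O, −78 °C; MgBr2·OEt2; then CuI (5 mol %), 5, THF–Me2S, −30 → 0 °C; aq. HCl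
Reagents that add atoms: none
Why: I/Li exchange and transmetalation proceed with retention of olefin geometry, and Cu-catalysed SN2 (alkyl–oxygen) opening of β-propiolactone by the alkenyl metal gives the 4-alkenoic acid directly.

**Step 4**
Reactants: 6
Product: 7 ((4aS,8aS)-5,5,8a-trimethyl-octahydro-2H-chromen-2-one, trans-fused)
Conditions: confined chiral IDPi (imidodiphosphorimidate) Brønsted acid (5 mol %), (CF3)3COH/CHCl3, −20 °C
Reagents that add atoms: none
Why: Brønsted-acid-initiated cation–olefin (biomimetic polyene) cyclisation: protonation of the isopropylidene, chair-like attack by the (E)-4,5-olefin and anti capture by the carboxyl give only the trans-fused lactone, while the chiral anion selects the olefin face so that C4a and C8a are both S (use the catalyst antipode that gives the natural ambrox/sclareolide sense).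

**Step 5**
Reactants: 7
Product: 8 ((4aS,8aS)-5,5,8a-trimethyl-octahydro-2H-chromen-2-ol, anomer mixture)
Conditions: DIBAL-H (1.1 equiv), CH2Cl2, −78 °C; Rochelle salt
Reagents that add atoms: none
Why: Partial lactone reduction stops at the aluminium hemiacetal at −78 °C, and neither stereocentre is touched.

**Step 6**
Reactants: 8
Product: 9 ((1S,2S)-2-(but-3-yn-1-yl)-1,3,3-trimethylcyclohexan-1-ol)
Conditions: Ohira–Bestmann reagent, K2CO3, MeOH, 0 °C → rt
Reagents that add atoms: dimethyl (1-diazo-2-oxopropyl)phosphonate, CC(=O)C(=[N+]=[N-])P(=O)(OC)OC (supplies the terminal alkyne carbon)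
Why: Seyferth–Gilbert (Ohira–Bestmann) homologation of the open hydroxy-aldehyde tautomer gives the terminal alkyne by 1,2-H shift of the alkylidene carbene and unmasks the tertiary alcohol without ionising it.

**Step 7**
Reactants: 9
Product: 10 ((1S,2S)-2-[(3E)-4-iodo-3-methylbut-3-en-1-yl]-1,3,3-trimethylcyclohexan-1-ol)
Conditions: AlMe3 (3.5 equiv), Cp2ZrCl2 (0.5 equiv), CH2Cl2, 0 °C → rt; then I2, THF, −30 °C
Reagents that add atoms: trimethylaluminium, C[Al](C)C (the methyl); iodine, II
Why: Negishi carboalumination/iodination again gives the E-vinyl iodide; the tertiary alcohol is masked in situ as its aluminium alkoxide and is not ionised at or below rt.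

**Step 8**
Reactants: 3
Product: 11 (geraniol, (2E)-3,7-dimethylocta-2,6-dien-1-ol)
Conditions: AlMe3 (2 equiv), Cp2ZrCl2 (20 mol %), CH2Cl2, rt; then n-BuLi, THF, −78 °C; (CH2O)n, → rt
Reagents that add atoms: trimethylaluminium, C[Al](C)C (the methyl); paraformaldehyde, C=O (the CH2OH carbon)
Why: Negishi carboalumination followed by hydroxymethylation of the alkenylaluminate with retention gives the E-allylic alcohol.

**Step 9**
Reactants: 11
Product: 12 (tert-butyl{[(2E)-3,7-dimethylocta-2,6-dien-1-yl]oxy}dimethylsilane)
Conditions: TBSCl, imidazole, DMF, rt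
Reagents that add atoms: TBSCl, CC(C)(C)[Si](C)(C)Cl
Why: Standard silylation protects the allylic alcohol against the two oxidations and the ylide that follow.

**Step 10**
Reactants: 12
Product: 13 ((2E,6E)-8-[(tert-butyldimethylsilyl)oxy]-2,6-dimethylocta-2,6-dien-1-ol)
Conditions: SeO2 (0.3 equiv), t-BuOOH (3 equiv), salicylic acid (10 mol %), CH2Cl2, 0 °C → rt
Reagents that add atoms: tert-butyl hydroperoxide, CC(C)(C)OO (terminal oxidant; oxygen delivered via SeO2, O=[Se]=O)
Why: Sharpless SeO2 allylic oxidation (ene/[2,3] sequence) hydroxylates the E-methyl of the more electron-rich terminal olefin; any over-oxidised aldehyde 14 is carried forward with 13.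

**Step 11**
Reactants: 13
Product: 14 ((2E,6E)-8-[(tert-butyldimethylsilyl)oxy]-2,6-dimethylocta-2,6-dienal)
Conditions: activated MnO2, CH2Cl2, rt
Reagents that add atoms: none
Why: Chemoselective allylic alcohol oxidation with MnO2 leaves the olefin geometry and the silyl ether intact.

**Step 12**
Reactants: 14
Product: 15 (tert-butyl{[(2E,6E)-3,7-dimethylnona-2,6,8-trien-1-yl]oxy}dimethylsilane)
Conditions: Ph3PCH3Br, KHMDS, THF, −78 → 0 °C
Reagents that add atoms: methylenetriphenylphosphorane, C=P(c1ccccc1)(c1ccccc1)c1ccccc1 (the CH2)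
Why: Wittig methylenation of the enal creates no new stereo-element and gives the 1,3-diene with a terminal vinyl group.

**Step 13**
Reactants: 15, 10
Product: 16 ((1S,2S)-2-[(3E,7E,11E)-13-[(tert-butyldimethylsilyl)oxy]-3,7,11-trimethyltrideca-3,7,11-trien-1-yl]-1,3,3-trimethylcyclohexan-1-ol)
Conditions: 15 (1.3 equiv), 9-BBN, THF, 0 °C → rt; then 10, PdCl2(dppf) (5 mol %), AsPh3, Cs2CO3, DMF/H2O, rt
Reagents that add atoms: none
Why: 9-BBN adds only to the terminal vinyl CH2 of the diene (as in the classical homogeraniol hydroboration), and B-alkyl Suzuki–Miyaura coupling with the vinyl iodide proceeds with retention to give the E-C10=C11 olefin; the free tertiary alcohol is tolerated.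

**Step 14**
Reactants: 16
Product: 17 (preluffariellolide A)
Conditions: TBAF, THF, 0 °C → rt
Reagents that add atoms: none
Why: Fluoride desilylation frees the primary allylic alcohol under conditions that do not affect the tertiary alcohol, the olefins or the stereocentres.

## Compound list

1 | 5-bromo-2-methylpent-2-ene | BrCCC=C(C)C | starting material
2 | lithium acetylide–ethylenediamine complex | [Li]C#C.NCCN | starting material
3 | 6-methylhept-5-en-1-yne | C#CCCC=C(C)C | intermediate
4 | (E)-1-iodo-2,6-dimethylhepta-1,5-diene | CC(C)=CCC/C(C)=C/I | intermediate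
5 | β-propiolactone (oxetan-2-one) | O=C1CCO1 | starting material
6 | (4E)-5,9-dimethyldeca-4,8-dienoic acid | CC(C)=CCC/C(C)=C/CCC(=O)O | intermediate
7 | (4aS,8aS)-5,5,8a-trimethyl-octahydro-2H-chromen-2-one | O=C1CC[C@H]2C(C)(C)CCC[C@]2(C)O1 | intermediate
8 | (4aS,8aS)-5,5,8a-trimethyl-octahydro-2H-chromen-2-ol | OC1CC[C@H]2C(C)(C)CCC[C@]2(C)O1 | intermediate
9 | (1S,2S)-2-(but-3-yn-1-yl)-1,3,3-trimethylcyclohexan-1-ol | C#CCC[C@H]1C(C)(C)CCC[C@]1(C)O | intermediate
10 | (1S,2S)-2-[(3E)-4-iodo-3-methylbut-3-en-1-yl]-1,3,3-trimethylcyclohexan-1-ol | I/C=C(\C)CC[C@H]1C(C)(C)CCC[C@]1(C)O | intermediate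
11 | geraniol | CC(C)=CCC/C(C)=C/CO | intermediate
12 | geranyl TBS ether | CC(C)=CCC/C(C)=C/CO[Si](C)(C)C(C)(C)C | intermediate
13 | (2E,6E)-8-(TBS-oxy)-2,6-dimethylocta-2,6-dien-1-ol | OC/C(C)=C/CC/C(C)=C/CO[Si](C)(C)C(C)(C)C | intermediate
14 | (2E,6E)-8-(TBS-oxy)-2,6-dimethylocta-2,6-dienal | O=C/C(C)=C/CC/C(C)=C/CO[Si](C)(C)C(C)(C)C | intermediate
15 | (2E,6E)-3,7-dimethylnona-2,6,8-trien-1-yl TBS ether | C=C/C(C)=C/CC/C(C)=C/CO[Si](C)(C)C(C)(C)C | intermediate
16 | TBS ether of preluffariellolide A | C/C(=C\CO[Si](C)(C)C(C)(C)C)CC/C=C(\C)CC/C=C(\C)CC[C@H]1C(C)(C)CCC[C@]1(C)O | intermediate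
17 | preluffariellolide A, (1S,2S)-2-[(3E,7E,11E)-13-hydroxy-3,7,11-trimethyltrideca-3,7,11-trien-1-yl]-1,3,3-trimethylcyclohexan-1-ol | C/C(=C\CO)CC/C=C(\C)CC/C=C(\C)CC[C@H]1C(C)(C)CCC[C@]1(C)O | target

## Summary

Total step count: 14.
Longest linear sequence: 9 steps (1 → 2 → 3 → 4 → 5 → 6 → 7 → 13 → 14). The other branch (1, 8–12, 13, 14) is 8 steps.

Steps most likely to fail, with fallbacks:

1. **Step 4 (enantioselective cyclisation).** The trans ring fusion is substrate-controlled, but the enantiomeric ratio on this short acid is unproven, and direct protolactonisation of the 4,5-olefin may compete. Fallback: cyclise racemically (ClSO3H or SnCl4, −78 °C) and resolve. Open (±)-7 with KOH, crystallise the hydroxy-carboxylate with a chiral amine such as 1-phenylethylamine, then acidify to relactonise the (4aS,8aS) enantiomer.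

2. **Step 13 (diene hydroboration/B-alkyl Suzuki).** Risks are incomplete regioselectivity on the conjugated diene and sluggish coupling. Fallback: form C8–C9 by allyl sulfone alkylation instead. Convert 9 to the allylic sulfone (carboalumination/CH2O, PBr3, PhSO2Na), alkylate its dianion with the allylic bromide made from 13, then remove the sulfone reductively (LiBHEt3, PdCl2(dppp)) and desilylate.

3. **Step 6 (Ohira–Bestmann on a hindered lactol).** The ring-closed lactol may react slowly. Fallback: add MeLi to lactone 7 to give the hydroxy methyl ketone, silylate the tertiary alcohol, and make the terminal alkyne by kinetic enol phosphate formation and elimination (LDA, ClP(O)(OEt)2; then LDA).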